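Ring A of the target carries substituents only on three adjacent atoms: C8 (oxygen), C8a (bonded to the lactone carbonyl C1) and C4a (bonded to the C4 methylene). C5, C6 and C7 are unsubstituted. A 1-methoxycyclohexa-1,3-diene and a chiral alk-2-ynoate map onto this pattern. One thermal operation forms C8–C8a and C4a–C5 and, by loss of ethene, aromatises ring A with the oxygen, the ester and the side chain in place. The ynoate is a silyl-protected (5R)-6-benzyloxy-5-hydroxyhex-2-ynoate made by an epoxide opening, and it carries the only stereocentre. The sensitive dienyl chain is attached last.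

Key step: step 3

Assumption: commercial diene 6 contains some 1-methoxycyclohexa-1,4-diene, which is taken to be an inert spectator in step 3, so 6 is used in excess.

Step 1
Reactants: 1 (R)-benzyl glycidyl ether; 2 methyl propiolate
Product: 4 methyl (5R)-6-(benzyloxy)-5-hydroxyhex-2-ynoate, via methyl 3-lithiopropiolate 3 (not isolated)
Conditions: 2 (2 equiv), n-BuLi (1.9 equiv), THF, −78 °C; BF3·OEt2 (2 equiv), then 1, −78 °C; aq NH4Cl quench at −78 °C
Reagents that add atoms: none
Why: Yamaguchi–Hirao alkynylation, in which the BF3-activated terminal epoxide is opened by the lithium acetylide through SN2 attack at the unsubstituted carbon at −78 °C (where the lithiated propiolate is stable), so the stereocentre of 1 is not touched and appears as (5R) in 4.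

Step 2
Reactants: 4 methyl (5R)-6-(benzyloxy)-5-hydroxyhex-2-ynoate
Product: 5 methyl (5R)-6-(benzyloxy)-5-[(tert-butyldimethylsilyl)oxy]hex-2-ynoate
Conditions: TBSOTf (1.2 equiv), 2,6-lutidine (1.5 equiv), CH2Cl2, −78 → 0 °C
Reagents that add atoms: tert-butyldimethylsilyl trifluoromethanesulfonate, CC(C)(C)[Si](C)(C)OS(=O)(=O)C(F)(F)F
Why: Silylation of a secondary alcohol with a silyl triflate and a hindered, non-nucleophilic base, chosen over imidazole or DMAP so that no amine adds to the ynoate; the carbinol centre is unaffected.

Step 3
Reactants: 5 methyl (5R)-6-(benzyloxy)-5-[(tert-butyldimethylsilyl)oxy]hex-2-ynoate; 6 1-methoxycyclohexa-1,3-diene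
Product: 8 methyl 2-[(2R)-3-(benzyloxy)-2-[(tert-butyldimethylsilyl)oxy]propyl]-6-methoxybenzoate, via bicyclo[2.2.2]octadiene adduct 7 (not isolated)
Conditions: 6 (3 equiv), BHT (cat.), neat, 185 °C, pressure tube, Ar; volatiles removed in vacuo
Reagents that add atoms: none
Why: A concerted normal-electron-demand [4+2] cycloaddition between the electron-rich dienol ether 6 and the electron-poor ynoate 5 gives the bicyclo[2.2.2]octa-2,5-diene 7, which at the same temperature loses ethene from its saturated two-carbon bridge by retro-[4+2]; this is the Alder–Rickert arene synthesis, established for 1-methoxycyclohexa-1,3-diene and alk-2-ynoates. Ring A is closed by intermolecular [4+2] annulation, with C8–C8a and C4a–C5 formed in the cycloaddition, and it becomes aromatic in the cycloreversion, which is irreversible because ethene leaves. No stereocentre is created in 8: the bridgehead centres of 7 (formed as a mixture) vanish on aromatisation, and the carbinol centre is separated from the alkyne by a methylene and has no acidic hydrogen, so it should survive the heating. The selectivity needed is regiochemical (methoxy next to the ester, side chain on its other flank); it is secured by the donor on diene C1, which puts the largest HOMO coefficient on C4 so that C4 bonds to the ynoate β-carbon and C1 to the α-carbon. Chemoselectivity is secured by the silyl ether, which keeps the hydroxyl from adding to the enol ether or the ynoate and from lactonising in the melt, and by the excess of 6, which offsets its thermal dimerisation.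

Step 4
Reactants: 8 methyl 2-[(2R)-3-(benzyloxy)-2-[(tert-butyldimethylsilyl)oxy]propyl]-6-methoxybenzoate
Product: 10 (R)-3-[(benzyloxy)methyl]-8-methoxyisochroman-1-one, via hydroxy ester 9 (not isolated)
Conditions: TsOH·H2O (0.3 equiv), MeOH, rt; then solvent switch to toluene, 100 °C
Reagents that add atoms: none
Why: Acid methanolysis of the secondary silyl ether gives hydroxy ester 9, which on heating with the same acid undergoes intramolecular transesterification (6-exo-trig acyl substitution) with loss of methanol; the carbinol C–O bond is never broken, so C3 keeps the (R) configuration, and the benzyl and aryl methyl ethers are stable to these conditions.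

Step 5
Reactants: 10 (R)-3-[(benzyloxy)methyl]-8-methoxyisochroman-1-one
Product: 11 (R)-8-hydroxy-3-(hydroxymethyl)isochroman-1-one
Conditions: BCl3 (4 equiv, 1 M in CH2Cl2), CH2Cl2, −78 → 0 °C; then H2O
Reagents that add atoms: none
Why: Lewis-acid ether cleavage, in which BCl3 chelated between the lactone carbonyl and the peri C8 methoxy group removes that methyl selectively and also cleaves the primary benzyl ether, while the secondary C3–O bond of the lactone (neither benzylic nor allylic at this stage) is left intact.

Step 6
Reactants: 11 (R)-8-hydroxy-3-(hydroxymethyl)isochroman-1-one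
Product: 12 (R)-8-hydroxy-1-oxoisochromane-3-carbaldehyde
Conditions: Dess–Martin periodinane (1.3 equiv), CH2Cl2, 0 °C → rt; aq Na2S2O3/NaHCO3 work-up; used crude
Reagents that add atoms: none
Why: Dess–Martin oxidation of the primary alcohol under mild, near-neutral conditions; the C8 phenol is hydrogen-bonded to the lactone carbonyl and electron-poor, so it should be oxidised far more slowly than the alcohol, and the aldehyde is taken on crude to avoid epimerisation at C3.

Step 7
Reactants: 12 (R)-8-hydroxy-1-oxoisochromane-3-carbaldehyde
Product: 13 (R)-8-hydroxy-3-[(E)-2-iodoethenyl]isochroman-1-one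
Conditions: CrCl2 (8 equiv), CHI3 (3 equiv), THF/1,4-dioxane (1:6), 0 °C → rt, dark
Reagents that add atoms: iodoform, IC(I)I
Why: Takai–Utimoto iodo-olefination, in which the geminal dichromium species from CHI3 and CrCl2 adds to the aldehyde and eliminates anti to give the (E)-vinyl iodide; the process is non-basic, so the α-acyloxy stereocentre and the lactone should be untouched, and the excess reagent allows for the acidic phenol.

Step 8
Reactants: 14 1-pentadecyne
Product: 15 (E)-4,4,5,5-tetramethyl-2-(pentadec-1-en-1-yl)-1,3,2-dioxaborolane
Conditions: pinacolborane (1.1 equiv), Cp2ZrHCl (5 mol%), Et3N (10 mol%), neat, 60 °C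
Reagents that add atoms: pinacolborane, CC1(C)OBOC1(C)C
Why: Catalysed hydroboration of a terminal alkyne, in which hydrozirconation by Cp2ZrHCl and transfer to boron deliver H and B syn and anti-Markovnikov, which fixes the (E) geometry of the alkenylboronate.

Step 9
Reactants: 13 (R)-8-hydroxy-3-[(E)-2-iodoethenyl]isochroman-1-one; 15 (E)-4,4,5,5-tetramethyl-2-(pentadec-1-en-1-yl)-1,3,2-dioxaborolane
Product: 16 (R)-3-[(1E,3E)-heptadeca-1,3-dien-1-yl]-8-hydroxyisochroman-1-one
Conditions: PdCl2(dppf)·CH2Cl2 (5 mol%), K3PO4 (3 equiv), THF/H2O (5:1), rt, degassed, dark; pH 6 buffer work-up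
Reagents that add atoms: none
Why: Suzuki–Miyaura alkenyl–alkenyl coupling, which retains the geometry of both partners and so gives the (1E,3E)-diene; oxidative addition of zerovalent palladium to the vinyl C–I bond at room temperature should be much faster than ionisation of the allylic lactone C–O bond, and the phenol is carried as its phenoxide and reprotonated on work-up.

Compound list
1 | (R)-benzyl glycidyl ether, (2R)-2-[(benzyloxy)methyl]oxirane | C1O[C@H]1COCc1ccccc1 | starting material
2 | methyl propiolate | C#CC(=O)OC | starting material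
3 | methyl 3-lithiopropiolate | [Li]C#CC(=O)OC | intermediate
4 | methyl (5R)-6-(benzyloxy)-5-hydroxyhex-2-ynoate | COC(=O)C#CC[C@@H](O)COCc1ccccc1 | intermediate
5 | methyl (5R)-6-(benzyloxy)-5-[(tert-butyldimethylsilyl)oxy]hex-2-ynoate | COC(=O)C#CC[C@@H](O[Si](C)(C)C(C)(C)C)COCc1ccccc1 | intermediate
6 | 1-methoxycyclohexa-1,3-diene | COC1=CC=CCC1 | starting material
7 | methyl 3-[(2R)-3-(benzyloxy)-2-[(tert-butyldimethylsilyl)oxy]propyl]-1-methoxybicyclo[2.2.2]octa-2,5-diene-2-carboxylate (mixture of bridgehead diastereomers) | COC(=O)C1=C(C[C@@H](O[Si](C)(C)C(C)(C)C)COCc2ccccc2)C2C=CC1(OC)CC2 | intermediate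
8 | methyl 2-[(2R)-3-(benzyloxy)-2-[(tert-butyldimethylsilyl)oxy]propyl]-6-methoxybenzoate | COC(=O)c1c(OC)cccc1C[C@@H](O[Si](C)(C)C(C)(C)C)COCc1ccccc1 | intermediate
9 | methyl 2-[(2R)-3-(benzyloxy)-2-hydroxypropyl]-6-methoxybenzoate | COC(=O)c1c(OC)cccc1C[C@@H](O)COCc1ccccc1 | intermediate
10 | (R)-3-[(benzyloxy)methyl]-8-methoxyisochroman-1-one | O(Cc1ccccc1)C[C@H]1Cc2cccc(OC)c2C(=O)O1 | intermediate
11 | (R)-8-hydroxy-3-(hydroxymethyl)isochroman-1-one | OC[C@H]1Cc2cccc(O)c2C(=O)O1 | intermediate
12 | (R)-8-hydroxy-1-oxoisochromane-3-carbaldehyde | O=C[C@H]1Cc2cccc(O)c2C(=O)O1 | intermediate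
13 | (R)-8-hydroxy-3-[(E)-2-iodoethenyl]isochroman-1-one | I/C=C/[C@H]1Cc2cccc(O)c2C(=O)O1 | intermediate
14 | 1-pentadecyne | CCCCCCCCCCCCCC#C | starting material
15 | (E)-4,4,5,5-tetramethyl-2-(pentadec-1-en-1-yl)-1,3,2-dioxaborolane | CCCCCCCCCCCCC/C=C/B1OC(C)(C)C(C)(C)O1 | intermediate
16 | (R)-3-[(1E,3E)-heptadeca-1,3-dien-1-yl]-8-hydroxyisochroman-1-one | CCCCCCCCCCCCC/C=C/C=C/[C@H]1Cc2cccc(O)c2C(=O)O1 | target

Total step count: 9. Longest linear sequence: 8 steps (steps 1–7 and 9); step 8 is a one-step side branch.

Steps most likely to fail

Step 3. The cycloaddition of the β-alkyl ynoate may be too slow to compete with thermal dimerisation and decomposition of the diene, ethene extrusion may be incomplete, or regiocontrol may erode. The fallback gives up the cycloaddition and starts from a preformed arene; it sets out from 1 and returns at 10. Commercial N,N-diethyl-2-methoxybenzamide F1 would be lithiated at C6 by amide-directed ortho-metalation (s-BuLi, TMEDA, THF, −78 °C) to N,N-diethyl-2-lithio-6-methoxybenzamide F2 (not isolated). This aryllithium would open epoxide 1 at its terminal carbon in the presence of BF3·OEt2 to give N,N-diethyl-2-[(2R)-3-(benzyloxy)-2-hydroxypropyl]-6-methoxybenzamide F3. Hydroxyl-assisted lactonisation (TsOH, toluene, reflux) would then expel diethylamine and give lactone 10.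

Step 6. The free phenol may be attacked by the hypervalent iodine oxidant, and the α-acyloxy aldehyde may lose configurational integrity or hydrate; the same free phenol may also consume reagent in step 7. The fallback keeps the phenol masked through both steps; it sets out from 10 and returns at 13. Hydrogenolysis of 10 (H2, palladium on carbon Pd/C, EtOAc) would remove only the benzyl group and give (R)-3-(hydroxymethyl)-8-methoxyisochroman-1-one F4. Dess–Martin oxidation would give (R)-8-methoxy-1-oxoisochromane-3-carbaldehyde F5, and Takai olefination (CrCl2, CHI3) would give (R)-3-[(E)-2-iodoethenyl]-8-methoxyisochroman-1-one F6. Chelation-controlled demethylation (BCl3, CH2Cl2, −78 °C) would then give vinyl iodide 13.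

Step 9. Zerovalent palladium may ionise the dienylic lactone C–O bond of the product, the aqueous base may open the lactone, or the diene may isomerise. The fallback is palladium-free and base-free in the coupling; it sets out from 14 and 13 and returns at 16. Ligand-controlled hydrostannation of 14 (Bu3SnH, Pd2(dba)3 cat., Cy3P·HBF4, iPr2NEt, CH2Cl2, 0 °C) would give (E)-tributyl(pentadec-1-en-1-yl)stannane F7. This would be coupled with 13 by a Stille-type reaction mediated by CuTC (copper thiophene-2-carboxylate, CuO2CC4H3S, monovalent copper) in NMP at 0 °C → rt, to give 16.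

Further compounds
F1 | step 3 | N,N-diethyl-2-methoxybenzamide (purchased) | CCN(CC)C(=O)c1ccccc1OC
F2 | step 3 | N,N-diethyl-2-lithio-6-methoxybenzamide | CCN(CC)C(=O)c1c([Li])cccc1OC
F3 | step 3 | N,N-diethyl-2-[(2R)-3-(benzyloxy)-2-hydroxypropyl]-6-methoxybenzamide | CCN(CC)C(=O)c1c(OC)cccc1C[C@@H](O)COCc1ccccc1
F4 | step 6 | (R)-3-(hydroxymethyl)-8-methoxyisochroman-1-one | OC[C@H]1Cc2cccc(OC)c2C(=O)O1
F5 | step 6 | (R)-8-methoxy-1-oxoisochromane-3-carbaldehyde | O=C[C@H]1Cc2cccc(OC)c2C(=O)O1
F6 | step 6 | (R)-3-[(E)-2-iodoethenyl]-8-methoxyisochroman-1-one | I/C=C/[C@H]1Cc2cccc(OC)c2C(=O)O1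
F7 | step 9 | (E)-tributyl(pentadec-1-en-1-yl)stannane | CCCCCCCCCCCCC/C=C/[Sn](CCCC)(CCCC)CCCC
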